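## Retrosynthetic overview

1. The target is a (2S)-flavanone. The last operation frees the 7-OH (MOM removal). Before that, the C8 prenyl group is delivered from O5 by a Claisen–Cope shift once ring C is closed, so the ring oxygen is fixed before the 5-OH appears and only the 8-prenyl isomer can form.
2. Key disconnection: the O1–C2 bond of ring C, made by an enantioselective intramolecular oxa-Michael addition of a 2'-hydroxychalcone. This step also sets C2.
3. The chalcone comes from a Claisen–Schmidt condensation of a ring A acetophenone with a ring B aldehyde.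
4. Ring A piece: 2',4',6'-trihydroxyacetophenone, 4-O-MOM, then mono-O-prenylation. Ring B piece: 3-bromo-4-methoxybenzaldehyde by Stille prenylation.
5. Ring order: rings A and B are bought as arenes; ring C is the only ring formed (step 5).

The route is written for the enantiomer of the catalyst below that gives the (2S) product. The facial sense of a new catalyst–substrate pair must be read from the first run; either hand of the catalyst can be made from the corresponding tert-leucine.

Catalyst for step 5, called BIMP: 1-[3,5-bis(trifluoromethyl)phenyl]-3-[3,3-dimethyl-1-{[tris(4-methoxyphenyl)-λ5-phosphanylidene]amino}butan-2-yl]thiourea, SMILES (stereochemistry not shown) CC(C)(C)C(CN=P(c1ccc(OC)cc1)(c1ccc(OC)cc1)c1ccc(OC)cc1)NC(=S)Nc1cc(C(F)(F)F)cc(C(F)(F)F)c1.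

Compound 4 is sold as the monohydrate and is dried (toluene azeotrope) before step 2. Eu(fod)3 is tris(6,6,7,7,8,8,8-heptafluoro-2,2-dimethyloctane-3,5-dionato)europium.

## Route

Step 1
Reactants: 1 3-bromo-4-methoxybenzaldehyde; 2 tributyl(3-methylbut-2-en-1-yl)stannane
Product: 3 4-methoxy-3-(3-methylbut-2-en-1-yl)benzaldehyde
Conditions: Pd(PPh3)4 (5 mol%), DMF, 100 °C
Reagents that add atoms: tributyl(3-methylbut-2-en-1-yl)stannane (2), CCCC[Sn](CCCC)(CCCC)CC=C(C)C
Why: Stille cross-coupling, in which zerovalent palladium inserts into the aryl C–Br bond, the prenyl group is transferred from tin and reductive elimination at the unhindered CH2 terminus gives the linear prenyl arene, the aldehyde being tolerated under these neutral conditions.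

Step 2
Reactants: 4 1-(2,4,6-trihydroxyphenyl)ethan-1-one; 5 chloromethyl methyl ether
Product: 6 1-[2,6-dihydroxy-4-(methoxymethoxy)phenyl]ethan-1-one
Conditions: MOMCl (1.0 equiv), i-Pr2NEt (1.1 equiv), CH2Cl2, 0 °C to rt
Reagents that add atoms: chloromethyl methyl ether (5), COCCl
Why: Williamson-type O-alkylation, selective because the 4-OH is the most acidic hydroxyl and the only one not held in a hydrogen bond to the acetyl carbonyl, so one equivalent of MOMCl goes there (the 2,4-bis-ether is removed by chromatography).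

Step 3
Reactants: 6 1-[2,6-dihydroxy-4-(methoxymethoxy)phenyl]ethan-1-one; 7 1-bromo-3-methylbut-2-ene
Product: 8 1-{2-hydroxy-4-(methoxymethoxy)-6-[(3-methylbut-2-en-1-yl)oxy]phenyl}ethan-1-one
Conditions: prenyl bromide (1.05 equiv), K2CO3 (1.5 equiv), acetone, reflux
Reagents that add atoms: 1-bromo-3-methylbut-2-ene (7), CC(C)=CCBr
Why: Williamson ether synthesis (SN2), in which the two ortho-hydroxyls of 6 are equivalent and, after the first O-alkylation, the remaining one is locked in a strong hydrogen bond to the carbonyl, so the reaction stops at the mono-ether.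

Step 4
Reactants: 8 1-{2-hydroxy-4-(methoxymethoxy)-6-[(3-methylbut-2-en-1-yl)oxy]phenyl}ethan-1-one; 3 4-methoxy-3-(3-methylbut-2-en-1-yl)benzaldehyde
Product: 10 (2E)-1-{2-hydroxy-4-(methoxymethoxy)-6-[(3-methylbut-2-en-1-yl)oxy]phenyl}-3-[4-methoxy-3-(3-methylbut-2-en-1-yl)phenyl]prop-2-en-1-one, via aldol adduct 9 (not isolated)
Conditions: KOH (50% aq., 10 equiv), EtOH, rt; work-up at 0 °C, pH 6
Reagents that add atoms: 4-methoxy-3-(3-methylbut-2-en-1-yl)benzaldehyde (3), COc1ccc(C=O)cc1CC=C(C)C
Why: Claisen–Schmidt (crossed aldol) condensation, in which the ketone enolate adds to the non-enolisable aldehyde and E1cB loss of water gives the (E)-enone, which stays ring-open as its phenoxide in strong base while the MOM and prenyl ethers are base-stable.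

Step 5
Reactants: 10 (2E)-1-{2-hydroxy-4-(methoxymethoxy)-6-[(3-methylbut-2-en-1-yl)oxy]phenyl}-3-[4-methoxy-3-(3-methylbut-2-en-1-yl)phenyl]prop-2-en-1-one
Product: 11 (2S)-2-[4-methoxy-3-(3-methylbut-2-en-1-yl)phenyl]-7-(methoxymethoxy)-5-[(3-methylbut-2-en-1-yl)oxy]-2,3-dihydro-4H-chromen-4-one
Conditions: BIMP catalyst (10 mol%) of the handedness that delivers the (2S) product, toluene, −20 °C; AcOH quench at −20 °C at full conversion
Reagents that add atoms: none
Why: Proposed new method: a bifunctional iminophosphorane–thiourea organocatalyst has not, to my knowledge, been used to cyclise a simple, non-activated 2'-hydroxychalcone; the iminophosphorane (a neutral superbase) deprotonates the chelated 2'-OH to a tight chiral aminophosphonium phenoxide ion pair while the thiourea hydrogen-bonds the enone carbonyl, so the phenoxide adds 6-endo-trig to one face of the β-carbon (forming the O1–C2 bond, ring C and the C2 stereocentre) and the aminophosphonium N–H then protonates the enolate at C3, the 6'-prenyloxy group twisting the aroyl unit so that closure is fast and downhill at −20 °C where the uncatalysed background and the ring-opening are slow; the closest known reactions are iminophosphorane-catalysed intramolecular oxa-Michael additions of alcohols to α,β-unsaturated esters and amides and cinchona–thiourea cyclisations of ester-activated 2'-hydroxychalcones.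

Step 6
Reactants: 11 (2S)-2-[4-methoxy-3-(3-methylbut-2-en-1-yl)phenyl]-7-(methoxymethoxy)-5-[(3-methylbut-2-en-1-yl)oxy]-2,3-dihydro-4H-chromen-4-one
Product: 14 (2S)-5-hydroxy-2-[4-methoxy-3-(3-methylbut-2-en-1-yl)phenyl]-7-(methoxymethoxy)-8-(3-methylbut-2-en-1-yl)-2,3-dihydro-4H-chromen-4-one, via ortho-dienone 12 (not isolated), via para-dienone 13 (not isolated)
Conditions: Eu(fod)3 (10 mol%), NaHCO3, PhCl, 85 °C
Reagents that add atoms: none
Why: Domino aromatic Claisen–Cope (para-Claisen) rearrangement, in which trivalent europium chelated between the C4 carbonyl and the O5 ether oxygen accelerates the [3,3] shift of the prenyl group to C6 as a 1,1-dimethylallyl group, the crowded dienone relays it by a second [3,3] shift to C8 as a normal prenyl group and tautomerisation gives the chelated 5-OH phenol, C2 taking no part and keeping its configuration.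

Step 7
Reactants: 14 (2S)-5-hydroxy-2-[4-methoxy-3-(3-methylbut-2-en-1-yl)phenyl]-7-(methoxymethoxy)-8-(3-methylbut-2-en-1-yl)-2,3-dihydro-4H-chromen-4-one
Product: 15 (2S)-5,7-dihydroxy-2-[4-methoxy-3-(3-methylbut-2-en-1-yl)phenyl]-8-(3-methylbut-2-en-1-yl)-2,3-dihydro-4H-chromen-4-one
Conditions: HCl (3 M aq.), MeOH, 40 °C
Reagents that add atoms: none
Why: Acid-catalysed acetal cleavage (MOM removal), in which the protonated acetal loses the phenol and the methoxymethyl cation is trapped by methanol, under conditions routinely used on prenylated flavanones and without base, so C2 is not opened by retro-oxa-Michael.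

## Compound list

1 | 3-bromo-4-methoxybenzaldehyde | COc1ccc(C=O)cc1Br | starting material
2 | tributyl(3-methylbut-2-en-1-yl)stannane | CCCC[Sn](CCCC)(CCCC)CC=C(C)C | starting material
3 | 4-methoxy-3-(3-methylbut-2-en-1-yl)benzaldehyde | COc1ccc(C=O)cc1CC=C(C)C | intermediate
4 | 1-(2,4,6-trihydroxyphenyl)ethan-1-one (2',4',6'-trihydroxyacetophenone) | CC(=O)c1c(O)cc(O)cc1O | starting material
5 | chloromethyl methyl ether (MOMCl) | COCCl | starting material
6 | 1-[2,6-dihydroxy-4-(methoxymethoxy)phenyl]ethan-1-one | CC(=O)c1c(O)cc(OCOC)cc1O | intermediate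
7 | 1-bromo-3-methylbut-2-ene (prenyl bromide) | CC(C)=CCBr | starting material
8 | 1-{2-hydroxy-4-(methoxymethoxy)-6-[(3-methylbut-2-en-1-yl)oxy]phenyl}ethan-1-one | CC(=O)c1c(O)cc(OCOC)cc1OCC=C(C)C | intermediate
9 | aldol adduct, racemic, formed in the flask and not isolated: 3-hydroxy-1-{2-hydroxy-4-(methoxymethoxy)-6-[(3-methylbut-2-en-1-yl)oxy]phenyl}-3-[4-methoxy-3-(3-methylbut-2-en-1-yl)phenyl]propan-1-one | COc1ccc(C(O)CC(=O)c2c(O)cc(OCOC)cc2OCC=C(C)C)cc1CC=C(C)C | intermediate
10 | (2E)-1-{2-hydroxy-4-(methoxymethoxy)-6-[(3-methylbut-2-en-1-yl)oxy]phenyl}-3-[4-methoxy-3-(3-methylbut-2-en-1-yl)phenyl]prop-2-en-1-one | COc1ccc(/C=C/C(=O)c2c(O)cc(OCOC)cc2OCC=C(C)C)cc1CC=C(C)C | intermediate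
11 | (2S)-2-[4-methoxy-3-(3-methylbut-2-en-1-yl)phenyl]-7-(methoxymethoxy)-5-[(3-methylbut-2-en-1-yl)oxy]-2,3-dihydro-4H-chromen-4-one | COc1ccc([C@@H]2CC(=O)c3c(OCC=C(C)C)cc(OCOC)cc3O2)cc1CC=C(C)C | intermediate
12 | ortho-dienone, formed in the flask and not isolated (C6 epimers): (2S)-2-[4-methoxy-3-(3-methylbut-2-en-1-yl)phenyl]-7-(methoxymethoxy)-6-(2-methylbut-3-en-2-yl)-2,3-dihydro-4H-chromene-4,5(6H)-dione | COc1ccc([C@@H]2CC(=O)C3=C(O2)C=C(OCOC)C(C(C)(C)C=C)C3=O)cc1CC=C(C)C | intermediate
13 | para-dienone, formed in the flask and not isolated (C8 epimers): (2S)-2-[4-methoxy-3-(3-methylbut-2-en-1-yl)phenyl]-7-(methoxymethoxy)-8-(3-methylbut-2-en-1-yl)-2,3-dihydro-4H-chromene-4,5(8H)-dione | COc1ccc([C@@H]2CC(=O)C3=C(O2)C(CC=C(C)C)C(OCOC)=CC3=O)cc1CC=C(C)C | intermediate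
14 | (2S)-5-hydroxy-2-[4-methoxy-3-(3-methylbut-2-en-1-yl)phenyl]-7-(methoxymethoxy)-8-(3-methylbut-2-en-1-yl)-2,3-dihydro-4H-chromen-4-one | COc1ccc([C@@H]2CC(=O)c3c(O)cc(OCOC)c(CC=C(C)C)c3O2)cc1CC=C(C)C | intermediate
15 | (2S)-5,7-dihydroxy-2-[4-methoxy-3-(3-methylbut-2-en-1-yl)phenyl]-8-(3-methylbut-2-en-1-yl)-2,3-dihydro-4H-chromen-4-one | COc1ccc([C@@H]2CC(=O)c3c(O)cc(O)c(CC=C(C)C)c3O2)cc1CC=C(C)C | target

## Step count and risks

Total step count: 7. Longest linear sequence: 6 steps (4 → 6 → 8 → 10 → 11 → 14 → 15); step 1 supplies aldehyde 3.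

The three steps most likely to fail are steps 5, 6 and 3.

**Step 5 (the new step).** The ee may be low, or it may erode because the free catalyst re-opens the flavanone once the chalcone is used up. The reaction is therefore quenched with AcOH at full conversion, and any racemic flavanone formed during step 4 is removed from 10 by chromatography beforehand. The ee is read by chiral HPLC and can be raised by recrystallising 11. The fallback uses known chemistry. It sets out from 10: NaOAc in refluxing EtOH closes ring C without stereocontrol and gives 11 as a 1:1 mixture with its mirror image. Preparative chiral SFC on an amylose tris(3,5-dimethylphenylcarbamate) column gives 11 and (2R)-2-[4-methoxy-3-(3-methylbut-2-en-1-yl)phenyl]-7-(methoxymethoxy)-5-[(3-methylbut-2-en-1-yl)oxy]-2,3-dihydro-4H-chromen-4-one F1. F1 is re-opened to chalcone 10 with KOH in EtOH and recycled. The fallback comes back to the route at 11.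

**Step 6.** The ortho-dienone 12 may tautomerise to the 6-(1,1-dimethylallyl) phenol instead of undergoing the second shift. The Lewis acid may also attack the MOM or prenyl ether, and hot Lewis-acid conditions could erode the ee (checked by chiral HPLC on 14). The fallback moves the oxygen-to-carbon prenyl shift to the acetophenone stage. It sets out from 8 and comes back to the route at 15.

- Heating 8 in N,N-diethylaniline at 200 °C (thermal para-Claisen–Cope, as used for xanthohumol-type acetophenones) passes through the ortho-dienone 2-acetyl-3-hydroxy-5-(methoxymethoxy)-6-(2-methylbut-3-en-2-yl)cyclohexa-2,4-dien-1-one F2 and the para-dienone 2-acetyl-3-hydroxy-5-(methoxymethoxy)-4-(3-methylbut-2-en-1-yl)cyclohexa-2,5-dien-1-one F3. It gives 1-[2,6-dihydroxy-4-(methoxymethoxy)-3-(3-methylbut-2-en-1-yl)phenyl]ethan-1-one F4.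
- MOMCl 5 with i-Pr2NEt protects the less hindered hydroxyl, the one not flanked by the prenyl group. This gives 1-[2-hydroxy-4,6-bis(methoxymethoxy)-3-(3-methylbut-2-en-1-yl)phenyl]ethan-1-one F5. This selectivity rests on sterics only, and any wrong isomer must be removed here.
- Condensation with 3 (KOH, EtOH) passes through the aldol adduct 3-hydroxy-1-[2-hydroxy-4,6-bis(methoxymethoxy)-3-(3-methylbut-2-en-1-yl)phenyl]-3-[4-methoxy-3-(3-methylbut-2-en-1-yl)phenyl]propan-1-one F6. It gives (2E)-1-[2-hydroxy-4,6-bis(methoxymethoxy)-3-(3-methylbut-2-en-1-yl)phenyl]-3-[4-methoxy-3-(3-methylbut-2-en-1-yl)phenyl]prop-2-en-1-one F7.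
- The only free phenol of F7 sits next to the prenyl group. Ring closure as in step 5 (or by the step 5 fallback) can therefore only give (2S)-5,7-bis(methoxymethoxy)-2-[4-methoxy-3-(3-methylbut-2-en-1-yl)phenyl]-8-(3-methylbut-2-en-1-yl)-2,3-dihydro-4H-chromen-4-one F8.
- HCl in MeOH removes both MOM groups and gives 15.

**Step 3.** The phenoxide of 6 is ambident, so C-prenylation of the electron-rich ring and double O-alkylation can compete. The fallback replaces phenoxide alkylation by a Mitsunobu etherification under neutral conditions, where no free phenoxide is present: 3-methylbut-2-en-1-ol, PPh3 and diisopropyl azodicarboxylate in THF at 0 °C. It sets out from 6 and comes back to the route at 8. It makes no new compound (F0).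

Steps 2 and 7 have close precedent on phloroacetophenones and on prenylated flavanones and are judged less risky.

## Further compounds

F0 | step 3 | none | none
F1 | step 5 | (2R)-2-[4-methoxy-3-(3-methylbut-2-en-1-yl)phenyl]-7-(methoxymethoxy)-5-[(3-methylbut-2-en-1-yl)oxy]-2,3-dihydro-4H-chromen-4-one | COc1ccc([C@H]2CC(=O)c3c(OCC=C(C)C)cc(OCOC)cc3O2)cc1CC=C(C)C
F2 | step 6 | 2-acetyl-3-hydroxy-5-(methoxymethoxy)-6-(2-methylbut-3-en-2-yl)cyclohexa-2,4-dien-1-one | CC(=O)C1=C(O)C=C(OCOC)C(C(C)(C)C=C)C1=O
F3 | step 6 | 2-acetyl-3-hydroxy-5-(methoxymethoxy)-4-(3-methylbut-2-en-1-yl)cyclohexa-2,5-dien-1-one | CC(=O)C1=C(O)C(CC=C(C)C)C(OCOC)=CC1=O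
F4 | step 6 | 1-[2,6-dihydroxy-4-(methoxymethoxy)-3-(3-methylbut-2-en-1-yl)phenyl]ethan-1-one | CC(=O)c1c(O)cc(OCOC)c(CC=C(C)C)c1O
F5 | step 6 | 1-[2-hydroxy-4,6-bis(methoxymethoxy)-3-(3-methylbut-2-en-1-yl)phenyl]ethan-1-one | CC(=O)c1c(OCOC)cc(OCOC)c(CC=C(C)C)c1O
F6 | step 6 | 3-hydroxy-1-[2-hydroxy-4,6-bis(methoxymethoxy)-3-(3-methylbut-2-en-1-yl)phenyl]-3-[4-methoxy-3-(3-methylbut-2-en-1-yl)phenyl]propan-1-one | COc1ccc(C(O)CC(=O)c2c(OCOC)cc(OCOC)c(CC=C(C)C)c2O)cc1CC=C(C)C
F7 | step 6 | (2E)-1-[2-hydroxy-4,6-bis(methoxymethoxy)-3-(3-methylbut-2-en-1-yl)phenyl]-3-[4-methoxy-3-(3-methylbut-2-en-1-yl)phenyl]prop-2-en-1-one | COc1ccc(/C=C/C(=O)c2c(OCOC)cc(OCOC)c(CC=C(C)C)c2O)cc1CC=C(C)C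
F8 | step 6 | (2S)-5,7-bis(methoxymethoxy)-2-[4-methoxy-3-(3-methylbut-2-en-1-yl)phenyl]-8-(3-methylbut-2-en-1-yl)-2,3-dihydro-4H-chromen-4-one | COc1ccc([C@@H]2CC(=O)c3c(OCOC)cc(OCOC)c(CC=C(C)C)c3O2)cc1CC=C(C)C
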